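The tetralin core is numbered so that C1 carries the C11–C16 side chain and C4 the methyl group; ring A is the arene and ring B the saturated carbocycle. Everything rests on disconnecting C2–C3, the unsubstituted two-carbon link of ring B that carries no stereochemistry and lies between the benzylic stereocentres C1 and C4. A Ramberg–Bäcklund contraction of a benzo-fused seven-membered sulfone deletes SO2 and, in one operation, forms the C2–C3 bond and closes ring B as a 1,4-dihydronaphthalene without touching a stereocentre. The precursor is a 1,5-disubstituted tetrahydro-3-benzothiepine 3,3-dioxide that already holds C1, C4, C11 and C15 in their final configurations, each set in open-chain intermediates.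

Key step: step 15

Assumption: for step 11 the (R) antipode of DTBM-SEGPHOS is written; the facial sense of the CuH catalyst on such α-substituted styrenes is to be confirmed on a model alkene, and the (S) ligand would be used if it proved opposite.

Step 1
Reactants: 1 (S)-3-bromo-2-methylpropan-1-ol
Product: 2 (S)-(3-bromo-2-methylpropoxy)(tert-butyl)dimethylsilane
Conditions: TBSCl, imidazole, CH2Cl2, 0 °C → rt
Reagents that add atoms: tert-butyldimethylsilyl chloride, CC(C)(C)[Si](C)(C)Cl
Why: Imidazole-promoted silyl ether formation on a primary alcohol is routine and does not involve the stereocentre, which becomes C15.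

Step 2
Reactants: 2 (S)-(3-bromo-2-methylpropoxy)(tert-butyl)dimethylsilane
Product: 4 (R)-5-(tert-butyldimethylsilyloxy)-4-methylpentan-1-ol, via Grignard reagent 3 (not isolated)
Conditions: Mg, THF, 40 °C; then CuBr·SMe2 (10 mol%), oxirane, −30 °C → rt; aq. NH4Cl
Reagents that add atoms: oxirane, C1CO1
Why: Grignard formation followed by copper-catalysed SN2 opening of oxirane is the classical two-carbon homologation to a primary alcohol, and the stereocentre is not at a reacting carbon.

Step 3
Reactants: 4 (R)-5-(tert-butyldimethylsilyloxy)-4-methylpentan-1-ol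
Product: 5 (R)-tert-butyl[(5-iodo-2-methylpentyl)oxy]dimethylsilane
Conditions: I2, PPh3, imidazole, CH2Cl2, 0 °C → rt
Reagents that add atoms: iodine, [I][I]
Why: Appel-type iodination converts the unbranched primary alcohol into the iodide by SN2 displacement of the oxyphosphonium group, leaving the silyl ether and the remote stereocentre untouched.

Step 4
Reactants: 6 2-bromo-3,4-dimethoxybenzaldehyde
Product: 7 rac-1-(2-bromo-3,4-dimethoxyphenyl)propan-1-ol
Conditions: EtMgBr, THF, 0 °C; aq. NH4Cl
Reagents that add atoms: ethylmagnesium bromide, CC[Mg]Br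
Why: Grignard addition to the aryl aldehyde is fast at 0 °C, where EtMgBr does not exchange with the aryl bromide; the carbinol centre is removed in the next step, so the racemate suffices.

Step 5
Reactants: 7 rac-1-(2-bromo-3,4-dimethoxyphenyl)propan-1-ol
Product: 8 1-(2-bromo-3,4-dimethoxyphenyl)propan-1-one
Conditions: Dess–Martin periodinane, CH2Cl2, rt
Reagents that add atoms: none
Why: Dess–Martin oxidation of a benzylic secondary alcohol to the aryl ethyl ketone proceeds under neutral conditions that spare the aryl bromide and the methyl ethers.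

Step 6
Reactants: 8 1-(2-bromo-3,4-dimethoxyphenyl)propan-1-one
Product: 9 SAMP hydrazone (S)-N-[(E)-1-(2-bromo-3,4-dimethoxyphenyl)propylidene]-2-(methoxymethyl)pyrrolidin-1-amine
Conditions: SAMP (1.3 equiv), TsOH (cat.), cyclohexane, reflux, Dean–Stark
Reagents that add atoms: (S)-1-amino-2-(methoxymethyl)pyrrolidine (SAMP), COC[C@@H]1CCCN1N
Why: Acid-catalysed hydrazone condensation installs the SAMP auxiliary, whose amino group should settle anti to the twisted aryl group and syn to the ethyl group that is deprotonated next.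

Step 7
Reactants: 9 SAMP hydrazone (S)-N-[(E)-1-(2-bromo-3,4-dimethoxyphenyl)propylidene]-2-(methoxymethyl)pyrrolidin-1-amine; 5 (R)-tert-butyl[(5-iodo-2-methylpentyl)oxy]dimethylsilane
Product: 11 alkylated SAMP hydrazone (S)-N-[(1E,2S,6R)-1-(2-bromo-3,4-dimethoxyphenyl)-7-(tert-butyldimethylsilyloxy)-2,6-dimethylheptylidene]-2-(methoxymethyl)pyrrolidin-1-amine, via lithium azaenolate 10 (not isolated)
Conditions: LiN(iPr)2, THF, 0 °C; then 5, −100 °C → rt
Reagents that add atoms: none
Why: In this SAMP-hydrazone alkylation the chelated lithium azaenolate (C=C E, C–N Z) is attacked by the primary iodide on the face left open by the methoxymethylpyrrolidine, which by analogy with the diethyl ketone series should set C11 as S; the amide base cannot form an aryne because the bromide has no ortho hydrogen.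

Step 8
Reactants: 11 alkylated SAMP hydrazone (S)-N-[(1E,2S,6R)-1-(2-bromo-3,4-dimethoxyphenyl)-7-(tert-butyldimethylsilyloxy)-2,6-dimethylheptylidene]-2-(methoxymethyl)pyrrolidin-1-amine
Product: 12 ketone (2S,6R)-1-(2-bromo-3,4-dimethoxyphenyl)-7-(tert-butyldimethylsilyloxy)-2,6-dimethylheptan-1-one
Conditions: O3, CH2Cl2, −78 °C; argon purge
Reagents that add atoms: ozone, [O-][O+]=O
Why: Ozonolytic cleavage of the hydrazone C=N bond releases the ketone under cold, neutral conditions, so the enolisable C11 centre is not epimerised; no alkene is present at this stage.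

Step 9
Reactants: 12 ketone (2S,6R)-1-(2-bromo-3,4-dimethoxyphenyl)-7-(tert-butyldimethylsilyloxy)-2,6-dimethylheptan-1-one
Product: 13 aryl bromide alkene {[(2R,6S)-7-(2-bromo-3,4-dimethoxyphenyl)-2,6-dimethyloct-7-en-1-yl]oxy}(tert-butyl)dimethylsilane
Conditions: Cp2Ti(μ-Cl)(μ-CH2)AlMe2, pyridine (cat.), THF/toluene, −40 °C → rt
Reagents that add atoms: Tebbe reagent Cp2Ti(μ-Cl)(μ-CH2)AlMe2, C[Al-]1(C)C[Ti](C2C=CC=C2)(C3C=CC=C3)[Cl+]1
Why: Tebbe methylenation is non-basic and accepts hindered enolisable ketones, so the carbonyl becomes the C1=C2 methylene without epimerising C11, which is no longer acidic afterwards.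

Step 10
Reactants: 13 aryl bromide alkene {[(2R,6S)-7-(2-bromo-3,4-dimethoxyphenyl)-2,6-dimethyloct-7-en-1-yl]oxy}(tert-butyl)dimethylsilane; 14 isopropenylboronic acid pinacol ester
Product: 15 diene {[(2R,6S)-7-[3,4-dimethoxy-2-(prop-1-en-2-yl)phenyl]-2,6-dimethyloct-7-en-1-yl]oxy}(tert-butyl)dimethylsilane
Conditions: Pd(OAc)2 (5 mol%), SPhos (10 mol%), K3PO4, toluene/H2O, 90 °C
Reagents that add atoms: none
Why: Suzuki–Miyaura coupling with a bulky biarylphosphine ligand joins the di-ortho-substituted aryl bromide to the alkenyl boronate, installing C4 with its methyl group and C3.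

Step 11
Reactants: 15 diene {[(2R,6S)-7-[3,4-dimethoxy-2-(prop-1-en-2-yl)phenyl]-2,6-dimethyloct-7-en-1-yl]oxy}(tert-butyl)dimethylsilane
Product: 17 diol (2S,3S,7R)-8-(tert-butyldimethylsilyloxy)-2-{2-[(2S)-1-hydroxypropan-2-yl]-3,4-dimethoxyphenyl}-3,7-dimethyloctan-1-ol, via bis(pinacol boronate) 16 (not isolated)
Conditions: CuCl (10 mol%), (R)-DTBM-SEGPHOS (11 mol%), KOtBu (20 mol%), HBpin (4 equiv), toluene, 40 °C; then NaOH, H2O2, THF/H2O, 0 °C
Reagents that add atoms: hydrogen peroxide, OO
Why: Copper hydride-catalysed asymmetric hydroboration of 1,1-disubstituted aryl alkenes places copper on the terminal carbon and hydride on the internal one, so the ligand sets both C1 and C4 (one antipode serves both, since the two alkenes present the same aryl/alkyl/methylene arrangement), and oxidation with retention should give the S,S diol.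

Step 12
Reactants: 17 diol (2S,3S,7R)-8-(tert-butyldimethylsilyloxy)-2-{2-[(2S)-1-hydroxypropan-2-yl]-3,4-dimethoxyphenyl}-3,7-dimethyloctan-1-ol
Product: 18 ditosylate (2S,3S,7R)-8-(tert-butyldimethylsilyloxy)-2-{3,4-dimethoxy-2-[(2S)-1-(tosyloxy)propan-2-yl]phenyl}-3,7-dimethyloctyl 4-methylbenzenesulfonate
Conditions: TsCl (3 equiv), Et3N, DMAP (cat.), CH2Cl2, 0 °C → rt
Reagents that add atoms: p-toluenesulfonyl chloride, Cc1ccc(cc1)S(Cl)(=O)=O
Why: Sulfonylation of two primary alcohols activates C2 and C3 for substitution without involving any stereocentre.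

Step 13
Reactants: 18 ditosylate (2S,3S,7R)-8-(tert-butyldimethylsilyloxy)-2-{3,4-dimethoxy-2-[(2S)-1-(tosyloxy)propan-2-yl]phenyl}-3,7-dimethyloctyl 4-methylbenzenesulfonate
Product: 19 cyclic sulfide tert-butyl{[(2R,6S)-6-[(1S,5S)-6,7-dimethoxy-5-methyl-1,2,4,5-tetrahydro-3-benzothiepin-1-yl]-2-methylheptyl]oxy}dimethylsilane
Conditions: Na2S·9H2O, DMF, 0.01 M, 60 °C
Reagents that add atoms: sodium sulfide, [Na+].[Na+].[S-2]
Why: Double SN2 thioetherification at high dilution closes the seven-membered sulfide, the ortho-phenylene unit holding the two arms together and the strongly nucleophilic sulfur outrunning ionisation or elimination; the substitutions occur at CH2 groups, not at stereocentres.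

Step 14
Reactants: 19 cyclic sulfide tert-butyl{[(2R,6S)-6-[(1S,5S)-6,7-dimethoxy-5-methyl-1,2,4,5-tetrahydro-3-benzothiepin-1-yl]-2-methylheptyl]oxy}dimethylsilane
Product: 20 cyclic sulfone (1S,5S)-1-[(2S,6R)-7-(tert-butyldimethylsilyloxy)-6-methylheptan-2-yl]-6,7-dimethoxy-5-methyl-1,2,4,5-tetrahydro-3-benzothiepine 3,3-dioxide
Conditions: mCPBA (2.3 equiv), CH2Cl2, 0 °C → rt
Reagents that add atoms: 3-chloroperbenzoic acid, OOC(=O)c1cccc(Cl)c1
Why: Peracid oxidation of a dialkyl sulfide to the sulfone is reliable, and the substrate has no alkene or other oxidisable group.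

Step 15
Reactants: 20 cyclic sulfone (1S,5S)-1-[(2S,6R)-7-(tert-butyldimethylsilyloxy)-6-methylheptan-2-yl]-6,7-dimethoxy-5-methyl-1,2,4,5-tetrahydro-3-benzothiepine 3,3-dioxide
Product: 23 trans-dihydronaphthalene tert-butyl{[(2R,6S)-6-[(1R,4R)-5,6-dimethoxy-4-methyl-1,4-dihydronaphthalen-1-yl]-2-methylheptyl]oxy}dimethylsilane, via α-bromo sulfone 21 (not isolated), via episulfone 22 (not isolated)
Conditions: CBr2F2 (excess), KOH/Al2O3, t-BuOH/CH2Cl2, 0–5 °C; crude product taken directly into step 16
Reagents that add atoms: none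
Why: KOH on alumina deprotonates one sulfonyl α-CH2 (C2 or C3, both leading to the same alkene), CBr2F2 brominates the carbanion, and deprotonation at the other α-carbon with 1,3-displacement of bromide gives the episulfone, which loses SO2 to leave the C2=C3 double bond. The closest known reaction is the Ramberg–Bäcklund reaction with in situ halogenation, established for contracting cyclic sulfones such as thiepane dioxides to cyclohexenes. Ring B is closed by ring contraction: a 3-exo-tet carbanion displacement forms the C2–C3 bond inside the bicyclic episulfone, and cheletropic extrusion of SO2 leaves the six-membered ring fused to ring A, the ring enforcing the cis alkene. No stereocentre is formed, and C1, C4, C11 and C15 are carried through unchanged because none is α to sulfur. The selectivity needed is deprotonation at the sulfonyl α-carbons and not at the benzylic, allylic C1–H and C4–H of the product; it is secured by the higher kinetic acidity of the α-sulfonyl positions, by the tertiary, shielded nature of C1–H and C4–H, by the cold heterogeneous base and short contact time, and by immediate hydrogenation, while monobromination is favoured because episulfone closure should outpace a second halogenation.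

Step 16
Reactants: 23 trans-dihydronaphthalene tert-butyl{[(2R,6S)-6-[(1R,4R)-5,6-dimethoxy-4-methyl-1,4-dihydronaphthalen-1-yl]-2-methylheptyl]oxy}dimethylsilane
Product: 24 tetralin tert-butyl{[(2R,6S)-6-[(1S,4R)-5,6-dimethoxy-4-methyl-1,2,3,4-tetrahydronaphthalen-1-yl]-2-methylheptyl]oxy}dimethylsilane
Conditions: H2 (1 atm), PtO2, EtOAc, rt
Reagents that add atoms: none
Why: Heterogeneous hydrogenation over platinum saturates the cis-disubstituted C2=C3 bond with little double-bond migration, removing the base- and air-sensitive dihydroarene before C1 or C4 can be scrambled; the descriptor at C1 changes only through CIP priorities.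

Step 17
Reactants: 24 tetralin tert-butyl{[(2R,6S)-6-[(1S,4R)-5,6-dimethoxy-4-methyl-1,2,3,4-tetrahydronaphthalen-1-yl]-2-methylheptyl]oxy}dimethylsilane
Product: 26 acid (5R,8S)-8-[(2S,6R)-7-(tert-butyldimethylsilyloxy)-6-methylheptan-2-yl]-3,4-dimethoxy-5-methyl-5,6,7,8-tetrahydronaphthalene-2-carboxylic acid, via C7 aryllithium 25 (not isolated)
Conditions: n-BuLi, TMEDA, Et2O, 0 °C → rt; CO2, −78 °C; 1 M HCl, 0 °C (brief)
Reagents that add atoms: carbon dioxide, O=C=O
Why: In this directed ortho-metalation and carboxylation C7–H is the only position ortho to a methoxy group, so lithiation should occur there as in the conversion of veratrole into 2,3-dimethoxybenzoic acid, the tertiary benzylic C–H bonds being kinetically much less acidic.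

Step 18
Reactants: 26 acid (5R,8S)-8-[(2S,6R)-7-(tert-butyldimethylsilyloxy)-6-methylheptan-2-yl]-3,4-dimethoxy-5-methyl-5,6,7,8-tetrahydronaphthalene-2-carboxylic acid
Product: 27 trihydroxy acid (5R,8S)-3,4-dihydroxy-8-[(2S,6R)-7-hydroxy-6-methylheptan-2-yl]-5-methyl-5,6,7,8-tetrahydronaphthalene-2-carboxylic acid
Conditions: BBr3 (6 equiv), CH2Cl2, −78 → 0 °C; H2O
Reagents that add atoms: none
Why: BBr3 ether cleavage demethylates both aryl methyl ethers (the one next to the carboxyl assisted by chelation) and converts the silyl ether into an alkoxyborane that is hydrolysed on work-up, the temperature being held at or below 0 °C so that the primary alkoxyborane is not turned into a bromide.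

Step 19
Reactants: 28 ferulic acid
Product: 29 vinyl ferulate
Conditions: vinyl acetate (excess), Hg(OAc)2 (cat.), H2SO4 (cat.), THF, rt
Reagents that add atoms: vinyl acetate, CC(=O)OC=C
Why: Mercury-catalysed transvinylation with vinyl acetate converts the carboxylic acid into its vinyl ester without acylating the phenol, the usual way to make hydroxycinnamate acyl donors.

Step 20
Reactants: 27 trihydroxy acid (5R,8S)-3,4-dihydroxy-8-[(2S,6R)-7-hydroxy-6-methylheptan-2-yl]-5-methyl-5,6,7,8-tetrahydronaphthalene-2-carboxylic acid; 29 vinyl ferulate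
Product: 30 target (5R,8S)-3,4-dihydroxy-8-[(2S,6R)-7-{[(2E)-3-(4-hydroxy-3-methoxyphenyl)prop-2-enoyl]oxy}-6-methylheptan-2-yl]-5-methyl-5,6,7,8-tetrahydronaphthalene-2-carboxylic acid
Conditions: 29 (3 equiv), immobilised Candida antarctica lipase B (Novozym 435), 4 Å molecular sieves, 2-methylbutan-2-ol/MeCN, 45 °C
Reagents that add atoms: none
Why: Lipase-catalysed irreversible transesterification with a vinyl ester acylates the primary aliphatic C16–OH and leaves the phenols and the hindered aromatic acid alone, the vinyl alcohol released tautomerising to acetaldehyde; no stereocentre is affected.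

Compound list
1 | (S)-3-bromo-2-methylpropan-1-ol | OC[C@H](C)CBr | starting material
2 | (S)-(3-bromo-2-methylpropoxy)(tert-butyl)dimethylsilane | CC(C)(C)[Si](C)(C)OC[C@H](C)CBr | intermediate
3 | [(2S)-3-(tert-butyldimethylsilyloxy)-2-methylpropyl]magnesium bromide | CC(C)(C)[Si](C)(C)OC[C@H](C)C[Mg]Br | intermediate (not isolated)
4 | (R)-5-(tert-butyldimethylsilyloxy)-4-methylpentan-1-ol | CC(C)(C)[Si](C)(C)OC[C@H](C)CCCO | intermediate
5 | (R)-tert-butyl[(5-iodo-2-methylpentyl)oxy]dimethylsilane | CC(C)(C)[Si](C)(C)OC[C@H](C)CCC[I] | intermediate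
6 | 2-bromo-3,4-dimethoxybenzaldehyde | O=Cc1ccc(OC)c(OC)c1Br | starting material
7 | rac-1-(2-bromo-3,4-dimethoxyphenyl)propan-1-ol | CCC(O)c1ccc(OC)c(OC)c1Br | intermediate
8 | 1-(2-bromo-3,4-dimethoxyphenyl)propan-1-one | CCC(=O)c1ccc(OC)c(OC)c1Br | intermediate
9 | (S)-N-[(E)-1-(2-bromo-3,4-dimethoxyphenyl)propylidene]-2-(methoxymethyl)pyrrolidin-1-amine (amino nitrogen syn to ethyl) | CC/C(=N\N1CCC[C@H]1COC)c1ccc(OC)c(OC)c1Br | intermediate
10 | lithium azaenolate of 9 (C=C with methyl trans to nitrogen; N–Li) | C/C=C(/N([Li])N1CCC[C@H]1COC)c1ccc(OC)c(OC)c1Br | intermediate (not isolated)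
11 | (S)-N-[(1E,2S,6R)-1-(2-bromo-3,4-dimethoxyphenyl)-7-(tert-butyldimethylsilyloxy)-2,6-dimethylheptylidene]-2-(methoxymethyl)pyrrolidin-1-amine | CC(C)(C)[Si](C)(C)OC[C@H](C)CCC[C@H](C)/C(=N\N1CCC[C@H]1COC)c1ccc(OC)c(OC)c1Br | intermediate
12 | (2S,6R)-1-(2-bromo-3,4-dimethoxyphenyl)-7-(tert-butyldimethylsilyloxy)-2,6-dimethylheptan-1-one | CC(C)(C)[Si](C)(C)OC[C@H](C)CCC[C@H](C)C(=O)c1ccc(OC)c(OC)c1Br | intermediate
13 | {[(2R,6S)-7-(2-bromo-3,4-dimethoxyphenyl)-2,6-dimethyloct-7-en-1-yl]oxy}(tert-butyl)dimethylsilane | CC(C)(C)[Si](C)(C)OC[C@H](C)CCC[C@H](C)C(=C)c1ccc(OC)c(OC)c1Br | intermediate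
14 | isopropenylboronic acid pinacol ester | CC(=C)B1OC(C)(C)C(C)(C)O1 | starting material
15 | {[(2R,6S)-7-[3,4-dimethoxy-2-(prop-1-en-2-yl)phenyl]-2,6-dimethyloct-7-en-1-yl]oxy}(tert-butyl)dimethylsilane | CC(C)(C)[Si](C)(C)OC[C@H](C)CCC[C@H](C)C(=C)c1ccc(OC)c(OC)c1C(C)=C | intermediate
16 | bis(pinacol boronate) corresponding to 17 (each CH2OH replaced by CH2Bpin, same spatial arrangement) | CC(C)(C)[Si](C)(C)OC[C@H](C)CCC[C@H](C)[C@H](CB2OC(C)(C)C(C)(C)O2)c1ccc(OC)c(OC)c1[C@H](C)CB3OC(C)(C)C(C)(C)O3 | intermediate (not isolated)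
17 | (2S,3S,7R)-8-(tert-butyldimethylsilyloxy)-2-{2-[(2S)-1-hydroxypropan-2-yl]-3,4-dimethoxyphenyl}-3,7-dimethyloctan-1-ol | CC(C)(C)[Si](C)(C)OC[C@H](C)CCC[C@H](C)[C@H](CO)c1ccc(OC)c(OC)c1[C@H](C)CO | intermediate
18 | (2S,3S,7R)-8-(tert-butyldimethylsilyloxy)-2-{3,4-dimethoxy-2-[(2S)-1-(tosyloxy)propan-2-yl]phenyl}-3,7-dimethyloctyl 4-methylbenzenesulfonate | CC(C)(C)[Si](C)(C)OC[C@H](C)CCC[C@H](C)[C@H](COS(=O)(=O)c2ccc(C)cc2)c1ccc(OC)c(OC)c1[C@H](C)COS(=O)(=O)c3ccc(C)cc3 | intermediate
19 | tert-butyl{[(2R,6S)-6-[(1S,5S)-6,7-dimethoxy-5-methyl-1,2,4,5-tetrahydro-3-benzothiepin-1-yl]-2-methylheptyl]oxy}dimethylsilane | CC(C)(C)[Si](C)(C)OC[C@H](C)CCC[C@H](C)[C@@H]1CSC[C@@H](C)c2c1ccc(OC)c2OC | intermediate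
20 | (1S,5S)-1-[(2S,6R)-7-(tert-butyldimethylsilyloxy)-6-methylheptan-2-yl]-6,7-dimethoxy-5-methyl-1,2,4,5-tetrahydro-3-benzothiepine 3,3-dioxide | CC(C)(C)[Si](C)(C)OC[C@H](C)CCC[C@H](C)[C@@H]1CS(=O)(=O)C[C@@H](C)c2c1ccc(OC)c2OC | intermediate
21 | 20 with one bromine on the sulfonyl α-carbon next to the methyl-bearing benzylic carbon (configuration at CHBr undefined; either α-carbon serves) | CC(C)(C)[Si](C)(C)OC[C@H](C)CCC[C@H](C)[C@@H]1CS(=O)(=O)C(Br)[C@@H](C)c2c1ccc(OC)c2OC | intermediate (not isolated)
22 | episulfone: thiirane 1,1-dioxide cis-fused across C2–C3 of the nascent ring B, other centres as in 20 | CC(C)(C)[Si](C)(C)OC[C@H](C)CCC[C@H](C)[C@@H]1C3C(S3(=O)=O)[C@@H](C)c2c1ccc(OC)c2OC | intermediate (not isolated)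
23 | tert-butyl{[(2R,6S)-6-[(1R,4R)-5,6-dimethoxy-4-methyl-1,4-dihydronaphthalen-1-yl]-2-methylheptyl]oxy}dimethylsilane (1,4-trans) | CC(C)(C)[Si](C)(C)OC[C@H](C)CCC[C@H](C)[C@@H]1C=C[C@@H](C)c2c1ccc(OC)c2OC | intermediate
24 | tert-butyl{[(2R,6S)-6-[(1S,4R)-5,6-dimethoxy-4-methyl-1,2,3,4-tetrahydronaphthalen-1-yl]-2-methylheptyl]oxy}dimethylsilane | CC(C)(C)[Si](C)(C)OC[C@H](C)CCC[C@H](C)[C@@H]1CC[C@@H](C)c2c1ccc(OC)c2OC | intermediate
25 | C7 aryllithium of 24 (lithium ortho to the C6 methoxy group) | CC(C)(C)[Si](C)(C)OC[C@H](C)CCC[C@H](C)[C@@H]1CC[C@@H](C)c2c1cc([Li])c(OC)c2OC | intermediate (not isolated)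
26 | (5R,8S)-8-[(2S,6R)-7-(tert-butyldimethylsilyloxy)-6-methylheptan-2-yl]-3,4-dimethoxy-5-methyl-5,6,7,8-tetrahydronaphthalene-2-carboxylic acid | CC(C)(C)[Si](C)(C)OC[C@H](C)CCC[C@H](C)[C@@H]1CC[C@@H](C)c2c1cc(C(=O)O)c(OC)c2OC | intermediate
27 | (5R,8S)-3,4-dihydroxy-8-[(2S,6R)-7-hydroxy-6-methylheptan-2-yl]-5-methyl-5,6,7,8-tetrahydronaphthalene-2-carboxylic acid | OC[C@H](C)CCC[C@H](C)[C@@H]1CC[C@@H](C)c2c1cc(C(=O)O)c(O)c2O | intermediate
28 | ferulic acid | COc1cc(/C=C/C(=O)O)ccc1O | starting material
29 | vinyl ferulate (ethenyl (2E)-3-(4-hydroxy-3-methoxyphenyl)prop-2-enoate) | COc1cc(/C=C/C(=O)OC=C)ccc1O | intermediate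
30 | (5R,8S)-3,4-dihydroxy-8-[(2S,6R)-7-{[(2E)-3-(4-hydroxy-3-methoxyphenyl)prop-2-enoyl]oxy}-6-methylheptan-2-yl]-5-methyl-5,6,7,8-tetrahydronaphthalene-2-carboxylic acid | COc1cc(/C=C/C(=O)OC[C@H](C)CCC[C@H](C)[C@@H]2CC[C@@H](C)c3c2cc(C(=O)O)c(O)c3O)ccc1O | target

Total step count: 20. Longest linear sequence: 16 steps (from 6 through steps 4–18 and 20, or equally from 1 through steps 1–3, 7–18 and 20).

Steps most likely to fail

Step 15. The contraction may suffer from repeated bromination at the sulfonyl α-carbons, from sluggish halogenation of the hindered CH2 groups, or from base-induced migration of the new double bond into conjugation with ring A, which would erase C1 or C4 or lead to aromatisation. The fallback makes the C2–C3 bond by carbanion alkylation instead of SO2 extrusion and never passes through the dihydroarene. It sets out from ditosylate 18: one tosylate is displaced with NaSPh (1 equiv, DMF, 0 °C; either arm may react and both converge, the less hindered arm next to C4 is written) to give the mono(phenyl sulfide) tosylate F1, which mCPBA oxidises to the phenyl sulfone tosylate F2. LiN(SiMe3)2 in THF (−78 → 0 °C) then forms the α-sulfonyl carbanion, which displaces the remaining tosylate in a 6-exo-tet closure to give the 3-(phenylsulfonyl)tetralin F3. Reductive desulfonylation with Mg in MeOH comes back to the route at tetralin 24.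

Step 11. Facial discrimination may be poor at the C1 alkene, where the twisted aryl group and the branched alkyl group are both large, and hydrocupration of the two crowded alkenes in one pot may stall after the first addition. The fallback separates the two stereo-defining events so that each can be run, checked and purified on its own. It sets out from aryl bromide 13: hydroboration of its single alkene (the same CuH system, or a borylcupration–protonation with B2pin2 and MeOH under a chiral NHC–CuCl catalyst, which prefers ortho-substituted aryl alkenes) gives the mono(boronate) bromide F4, whose C1 epimer is removable by chromatography because C11 and C15 make it a diastereomer. Suzuki–Miyaura coupling with 14 under the conditions of step 10, to which a primary alkyl pinacol boronate is inert, gives the isopropenyl mono(boronate) F5. CuH hydroboration of its α-methylstyrene unit, the best-precedented substrate class, comes back to the route at bis(boronate) 16, which is oxidised to 17 as in step 11.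

Step 20. The enzyme may not accept the bulky, β-branched and acidic substrate, or turnover with the weakly electrophilic cinnamoyl donor may be too slow. The fallback is a chemical esterification with temporary masking of the aromatic acid. It sets out from trihydroxy acid 27: diphenyldiazomethane (acetone, rt) esterifies only the carboxylic acid to give the benzhydryl ester F6. A Mitsunobu reaction with ferulic acid 28 (PPh3, DIAD, THF, 0 °C → rt), in which the carboxylic acid and not the phenols acts as the pronucleophile, gives the benzhydryl ester ferulate F7. TFA with anisole in CH2Cl2 at 0 °C removes the benzhydryl group and comes back to the route at target 30.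

Further compounds
F1 | step 15 | (2S,3S,7R)-8-(tert-butyldimethylsilyloxy)-2-{3,4-dimethoxy-2-[(2S)-1-(phenylsulfanyl)propan-2-yl]phenyl}-3,7-dimethyloctyl 4-methylbenzenesulfonate | CC(C)(C)[Si](C)(C)OC[C@H](C)CCC[C@H](C)[C@H](COS(=O)(=O)c2ccc(C)cc2)c1ccc(OC)c(OC)c1[C@H](C)CSc3ccccc3
F2 | step 15 | (2S,3S,7R)-8-(tert-butyldimethylsilyloxy)-2-{3,4-dimethoxy-2-[(2S)-1-(phenylsulfonyl)propan-2-yl]phenyl}-3,7-dimethyloctyl 4-methylbenzenesulfonate | CC(C)(C)[Si](C)(C)OC[C@H](C)CCC[C@H](C)[C@H](COS(=O)(=O)c2ccc(C)cc2)c1ccc(OC)c(OC)c1[C@H](C)CS(=O)(=O)c3ccccc3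
F3 | step 15 | 24 bearing a phenylsulfonyl group on C3 (configuration at C3 undefined) | CC(C)(C)[Si](C)(C)OC[C@H](C)CCC[C@H](C)[C@@H]1CC(S(=O)(=O)c3ccccc3)[C@@H](C)c2c1ccc(OC)c2OC
F4 | step 11 | mono(pinacol boronate) from 13 (CH2Bpin on the C1 carbon, bromide retained) | CC(C)(C)[Si](C)(C)OC[C@H](C)CCC[C@H](C)[C@H](CB2OC(C)(C)C(C)(C)O2)c1ccc(OC)c(OC)c1Br
F5 | step 11 | isopropenyl mono(pinacol boronate) (bromide of F4 replaced by prop-1-en-2-yl) | CC(C)(C)[Si](C)(C)OC[C@H](C)CCC[C@H](C)[C@H](CB2OC(C)(C)C(C)(C)O2)c1ccc(OC)c(OC)c1C(C)=C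
F6 | step 20 | benzhydryl (5R,8S)-3,4-dihydroxy-8-[(2S,6R)-7-hydroxy-6-methylheptan-2-yl]-5-methyl-5,6,7,8-tetrahydronaphthalene-2-carboxylate | OC[C@H](C)CCC[C@H](C)[C@@H]1CC[C@@H](C)c2c1cc(C(=O)OC(c3ccccc3)c4ccccc4)c(O)c2O
F7 | step 20 | benzhydryl ester of target 30 | COc1cc(/C=C/C(=O)OC[C@H](C)CCC[C@H](C)[C@@H]2CC[C@@H](C)c3c2cc(C(=O)OC(c4ccccc4)c5ccccc5)c(O)c3O)ccc1O
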